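**Plan**

1. Retrosynthesis: after removal of two phenol acetates, ring D (the cyclohexene) is cut in one stroke through C-1'–C-2' and C-4'–C-5'. This leaves a 1-aryl-2-isopropylallyl cation (C-1', C-6', C-5') on the flavanone and an isobutene 1,3-dianion equivalent (C-2', C-3', C-4'), the gem-disilane 14.
2. Enabling feature: C-1' is benzylic to ring A, para to O-1 and flanked by O-5 and O-7, so it can carry positive charge twice (first as the allyl cation, then again after protonation at C-6'). The C-2'=C-3' olefin lies exactly where a vinylsilane terminator leaves it.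
3. The cation precursor 10 is cut at C-1'–C-6' (alkenylchromium plus aldehyde) and at C-6–C-1' (formylation ortho to the chelated 5-OH of (S)-pinocembrin, whose only free ortho carbon is C-6).
4. Forward: rings A, B and C are bought as (S)-pinocembrin; the C-6 side chain is built (steps 1–3, 5); ring D is closed from the two three-carbon pieces (step 7); the acetates are removed (step 8).
5. Stereochemistry: C-2 comes from the chiral pool and is kept by avoiding base. C-1' and C-6' are both set in step 7, the absolute sense by a chiral counter-anion and the trans relation by a chair closure.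

Key step: step 7

Remark: (2S)-pinocembrin of high enantiomeric purity and 3-methyl-2-methylenebutanal (needed only in a fallback) are taken to be commercial.

**Route**

Step 1
Reactants: 1 (2S)-5,7-dihydroxy-2-phenylchroman-4-one ((S)-pinocembrin)
Product: 2 (2S)-7-acetoxy-5-hydroxy-2-phenylchroman-4-one
Conditions: Ac2O (1.05 equiv), pyridine (1.5 equiv), CH2Cl2, 0 °C
Reagents that add atoms: acetic anhydride CC(=O)OC(C)=O
Why: Selective O-acylation: the 7-OH is the acidic, unchelated phenol whereas the 5-OH is locked in a hydrogen bond to the C-4 carbonyl, so one equivalent of anhydride should acylate O-7 only, and no stereocentre is touched.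

Step 2
Reactants: 2 (2S)-7-acetoxy-5-hydroxy-2-phenylchroman-4-one
Product: 4 (2S)-7-acetoxy-5-hydroxy-4-oxo-2-phenylchroman-6-carbaldehyde, via chloro(methoxy)methyl arene 3 (not isolated)
Conditions: Cl2CHOCH3 (1.3 equiv), TiCl4 (2.5 equiv), CH2Cl2, −20 to 0 °C; then ice-cold 1 M HCl
Reagents that add atoms: dichloromethyl methyl ether COC(Cl)Cl; water O
Why: Rieche formylation: the titanium phenoxide at O-5 should deliver the electrophile to its only free ortho carbon, C-6 (C-8 is ortho only to the acetoxy and ring oxygens), the α-chloro ether is hydrolysed on work-up, and the cold, base-free medium should leave C-2 untouched.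

Step 3
Reactants: 4 (2S)-7-acetoxy-5-hydroxy-4-oxo-2-phenylchroman-6-carbaldehyde
Product: 5 (2S)-5,7-diacetoxy-4-oxo-2-phenylchroman-6-carbaldehyde
Conditions: Ac2O (1.5 equiv), pyridine, DMAP (5 mol %), CH2Cl2, 0 °C
Reagents that add atoms: acetic anhydride CC(=O)OC(C)=O
Why: DMAP-catalysed O-acylation of the now doubly chelated, acidic 5-OH masks the last phenol, so that later neither an ortho-quinone methide nor a 2H-chromene can form from the side chain.

Step 4
Reactants: 6 3-methylbutan-2-one
Product: 8 3-methylbut-1-en-2-yl trifluoromethanesulfonate, via lithium enolate 7 (not isolated)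
Conditions: LiN(iPr)2 (1.05 equiv), THF, −78 °C; then PhN(SO2CF3)2, −78 to 0 °C
Reagents that add atoms: N-phenylbis(trifluoromethanesulfonimide) O=S(=O)(N(c1ccccc1)S(=O)(=O)C(F)(F)F)C(F)(F)F
Why: Enol triflate synthesis: kinetic deprotonation at the methyl group followed by O-sulfonylation should give the terminal alkenyl triflate.

Step 5
Reactants: 5 (2S)-5,7-diacetoxy-4-oxo-2-phenylchroman-6-carbaldehyde; 8 3-methylbut-1-en-2-yl trifluoromethanesulfonate
Product: 10 (2S)-5,7-diacetoxy-6-(1-hydroxy-3-methyl-2-methylenebutyl)-2-phenylchroman-4-one (both carbinol epimers), via alkenylchromium dichloride 9 (not isolated)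
Conditions: CrCl2 (4 equiv), NiCl2 (2 mol %), DMF, 20 °C; work-up at pH 7
Reagents that add atoms: none
Why: Nozaki–Hiyama–Kishi coupling: zerovalent nickel and CrCl2 turn the triflate into an alkenyl species of trivalent chromium that should add to the aldehyde but not to the C-4 ketone or the aryl acetates; the new carbinol centre forms unselectively, which is harmless because step 7 ionises it.

Step 6
Reactants: 11 chlorobis(trimethylsilyl)methane; 12 2-bromopropene
Product: 14 3,3-bis(trimethylsilyl)-2-methylprop-1-ene, via Grignard reagent 13 (not isolated)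
Conditions: Mg, Et2O, reflux; then 12, NiCl2(dppp) (2 mol %; dppp = Ph2P(CH2)3PPh2), Et2O, reflux
Reagents that add atoms: none
Why: Kumada coupling of an α-silylalkyl Grignard reagent with an alkenyl bromide, the standard way to allylsilanes, should extend to the bis(silyl)methyl reagent.

Step 7
Reactants: 10 (2S)-5,7-diacetoxy-6-(1-hydroxy-3-methyl-2-methylenebutyl)-2-phenylchroman-4-one; 14 3,3-bis(trimethylsilyl)-2-methylprop-1-ene
Product: 16 (2S)-5,7-diacetoxy-6-[(1S,6S)-3-methyl-6-(propan-2-yl)cyclohex-2-en-1-yl]-2-phenylchroman-4-one, via dienyl vinylsilane 15 (not isolated)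
Conditions: chiral BINOL-derived imidodiphosphorimidate Brønsted acid with N-triflyl groups (IDPi type, 5 mol %, antipode fixed by screening), 14 (1.5 equiv), CH2Cl2–(CF3)2CHOH 5:1, −60 to −20 °C
Reagents that add atoms: none
Why: Proposed new method: the acid ionises the benzylic and allylic carbinol of 10 to an ion-paired 1-aryl-2-isopropylallyl cation, whose CH2 terminus (C-5') is attacked by the terminal CH2 of 14 in a Hosomi–Sakurai SE2' step that sheds one silyl group and leaves vinylsilane 15; protonation of the styrene of 15 at C-6' regenerates the cation at C-1', the vinylsilane closes on it by ipso attack at C-2', and loss of the second silyl group fixes the olefin at C-2'=C-3', the carbinol oxygen and both silyl groups leaving as hexamethyldisiloxane. The closest known reaction types are Lewis acid allylations by 3,3-bis(silyl)propenes that deliver vinylsilanes, vinylsilane-terminated cation cyclisations, and confined chiral acids that steer proton-initiated cation–olefin cyclisations and silylium Hosomi–Sakurai reactions through a chiral ion pair; their union in one flask on an allyl cation is new. Ring D closes in a 6-endo-trig mode with respect to the vinylsilane through a chair transition state. C-1' is set by the face of the benzylic cation that the chiral counter-anion leaves open, and C-6' follows from it because the isopropyl group sits equatorial in the chair (trans); the two C-6' epimers of the cation should interconvert by reversible protonation, so the matched one is drained. The step needs attack at C-5' and not at C-1' of the allyl cation, which the two ortho acetoxy groups and the isopropyl group should secure by shielding C-1', and it needs the olefin to end at C-2'=C-3', which the silicon on C-2' secures; the remote C-2 centre plays no part, and the acetylated phenols cannot add to cationic intermediates.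

Step 8
Reactants: 16 (2S)-5,7-diacetoxy-6-[(1S,6S)-3-methyl-6-(propan-2-yl)cyclohex-2-en-1-yl]-2-phenylchroman-4-one
Product: 17 (2S)-5,7-dihydroxy-6-[(1S,6S)-3-methyl-6-(propan-2-yl)cyclohex-2-en-1-yl]-2-phenylchroman-4-one (target)
Conditions: NH4OAc (10 equiv), MeOH–H2O 4:1, 20 °C
Reagents that add atoms: none
Why: Near-neutral methanolysis of aryl acetates should free both phenols without the base that opens ring C (loss of C-2 configuration) and without the acid that adds a phenol to the C-2'=C-3' olefin.

**Compound list**

1 | (2S)-5,7-dihydroxy-2-phenylchroman-4-one ((S)-pinocembrin) | O=C1C[C@@H](c2ccccc2)Oc2cc(O)cc(O)c12 | starting material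
2 | (2S)-7-acetoxy-5-hydroxy-2-phenylchroman-4-one | CC(=O)Oc1cc(O)c2C(=O)C[C@@H](c3ccccc3)Oc2c1 | intermediate
3 | (2S)-7-acetoxy-6-[chloro(methoxy)methyl]-5-hydroxy-2-phenylchroman-4-one (present as its titanium phenoxide) | COC(Cl)c1c(OC(C)=O)cc2c(c1O)C(=O)C[C@@H](c1ccccc1)O2 | intermediate (not isolated)
4 | (2S)-7-acetoxy-5-hydroxy-4-oxo-2-phenylchroman-6-carbaldehyde | O=Cc1c(OC(C)=O)cc2c(c1O)C(=O)C[C@@H](c1ccccc1)O2 | intermediate
5 | (2S)-5,7-diacetoxy-4-oxo-2-phenylchroman-6-carbaldehyde | O=Cc1c(OC(C)=O)cc2c(c1OC(C)=O)C(=O)C[C@@H](c1ccccc1)O2 | intermediate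
6 | 3-methylbutan-2-one | CC(=O)C(C)C | starting material
7 | lithium 3-methylbut-1-en-2-olate | [Li]OC(=C)C(C)C | intermediate (not isolated)
8 | 3-methylbut-1-en-2-yl trifluoromethanesulfonate | C=C(OS(=O)(=O)C(F)(F)F)C(C)C | intermediate
9 | dichloro(3-methylbut-1-en-2-yl)chromium | C=C([Cr](Cl)Cl)C(C)C | intermediate (not isolated)
10 | (2S)-5,7-diacetoxy-6-(1-hydroxy-3-methyl-2-methylenebutyl)-2-phenylchroman-4-one (both carbinol epimers) | C=C(C(C)C)C(O)c1c(OC(C)=O)cc2c(c1OC(C)=O)C(=O)C[C@@H](c1ccccc1)O2 | intermediate
11 | chlorobis(trimethylsilyl)methane | C[Si](C)(C)C(Cl)[Si](C)(C)C | starting material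
12 | 2-bromopropene | CC(Br)=C | starting material
13 | [bis(trimethylsilyl)methyl]magnesium chloride | C[Si](C)(C)C([Mg]Cl)[Si](C)(C)C | intermediate (not isolated)
14 | 3,3-bis(trimethylsilyl)-2-methylprop-1-ene | C=C(C)C([Si](C)(C)C)[Si](C)(C)C | intermediate
15 | (2S)-5,7-diacetoxy-6-[2-isopropyl-5-methyl-6-(trimethylsilyl)hexa-1,5-dienyl]-2-phenylchroman-4-one (olefin geometries not defined) | C[Si](C)(C)C=C(C)CCC(C(C)C)=Cc1c(OC(C)=O)cc2c(c1OC(C)=O)C(=O)C[C@@H](c1ccccc1)O2 | intermediate (not isolated)
16 | (2S)-5,7-diacetoxy-6-[(1S,6S)-3-methyl-6-(propan-2-yl)cyclohex-2-en-1-yl]-2-phenylchroman-4-one | CC1=C[C@@H](c2c(OC(C)=O)cc3c(c2OC(C)=O)C(=O)C[C@@H](c2ccccc2)O3)[C@H](C(C)C)CC1 | intermediate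
17 | (2S)-5,7-dihydroxy-6-[(1S,6S)-3-methyl-6-(propan-2-yl)cyclohex-2-en-1-yl]-2-phenylchroman-4-one | CC1=C[C@@H](c2c(O)cc3c(c2O)C(=O)C[C@@H](c2ccccc2)O3)[C@H](C(C)C)CC1 | target

**Count and risks**

Total step count: 8. Longest linear sequence: 6 steps (steps 1, 2, 3, 5, 7, 8).

Steps most likely to fail:

Step 7 (labelled step). Three things may go wrong. The vinylsilane may be protodesilylated before ring closure, so that the olefin position is no longer controlled. The counter-anion may give poor facial selectivity at C-1', so that the (1'R,6'R) diastereomer forms as well. The allyl cation may be attacked at C-1' instead of C-5'. The fallback is the known acid-mediated Friedel–Crafts terpenylation of a phloroglucinol-type ring, and it sets out from 1. Compound 1 and commercial (4R)-p-mentha-2,8-dien-1-ol (CC1(O)C=C[C@H](C(C)=C)CC1) with p-TsOH·H2O (or BF3·OEt2 on Al2O3) in CH2Cl2 should give (2S)-5,7-dihydroxy-6-[(1R,6R)-3-methyl-6-(prop-1-en-2-yl)cyclohex-2-en-1-yl]-2-phenylchroman-4-one F1. The arene should enter trans to the isopropenyl group, as in cannabidiol-type couplings, and the isomer from substitution at C-8 would have to be separated. Selective saturation of the isopropenyl group with H2 over RhCl(PPh3)3 then returns to the route at 17.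

Step 2. Electrophilic attack may occur at C-8 as well as C-6, and the Lewis acid may open ring C with loss of configuration at C-2. The fallback sets out from 2 and replaces direct formylation by halogenation and carbonylation. Iodination ortho to the free 5-OH with benzyltrimethylammonium dichloroiodate and CaCO3 in CH2Cl2–MeOH should give (2S)-7-acetoxy-5-hydroxy-6-iodo-2-phenylchroman-4-one F2. Reductive carbonylation (Pd(PPh3)4, CO at 1 atm, Bu3SnH, toluene, 50 °C) then returns to the route at 4.

Step 5. An acetyl group may transfer from O-5 or O-7 to the new chromium alkoxide; loss of the benzylic acetate and closure of the freed phenol onto the allyl terminus would follow. The fallback sets out from 2 and makes the carbinol without any alkoxide. 3-Methyl-2-methylenebutan-1-ol F3 is made from 3-methyl-2-methylenebutanal (NaBH4, CeCl3·7H2O, MeOH, 0 °C). Mitsunobu etherification of the 5-OH of 2 with F3 (PPh3, diisopropyl azodicarboxylate, THF) should give (2S)-7-acetoxy-5-[(3-methyl-2-methylenebutyl)oxy]-2-phenylchroman-4-one F4. Aromatic Claisen rearrangement catalysed by Eu(fod)3 [tris(6,6,7,7,8,8,8-heptafluoro-2,2-dimethyloctane-3,5-dionato)europium] in CHCl3 at 60 °C moves the allyl group to C-6, the only free ortho carbon, to give (2S)-7-acetoxy-5-hydroxy-6-(3-methyl-2-methylenebutyl)-2-phenylchroman-4-one F5. Acetylation (Ac2O, pyridine, DMAP) gives (2S)-5,7-diacetoxy-6-(3-methyl-2-methylenebutyl)-2-phenylchroman-4-one F6. Allylic oxidation at the benzylic CH2 (SeO2 cat., t-BuOOH, CH2Cl2, 20 °C) then returns to the route at 10.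

Further compounds
F1 | step 7 | (2S)-5,7-dihydroxy-6-[(1R,6R)-3-methyl-6-(prop-1-en-2-yl)cyclohex-2-en-1-yl]-2-phenylchroman-4-one | CC1=C[C@@H](c2c(O)cc3c(c2O)C(=O)C[C@@H](c2ccccc2)O3)[C@H](C(C)=C)CC1
F2 | step 2 | (2S)-7-acetoxy-5-hydroxy-6-iodo-2-phenylchroman-4-one | Ic1c(OC(C)=O)cc2c(c1O)C(=O)C[C@@H](c1ccccc1)O2
F3 | step 5 | 3-methyl-2-methylenebutan-1-ol | C=C(CO)C(C)C
F4 | step 5 | (2S)-7-acetoxy-5-[(3-methyl-2-methylenebutyl)oxy]-2-phenylchroman-4-one | C=C(COc1c2C(=O)C[C@@H](c3ccccc3)Oc2cc(OC(C)=O)c1)C(C)C
F5 | step 5 | (2S)-7-acetoxy-5-hydroxy-6-(3-methyl-2-methylenebutyl)-2-phenylchroman-4-one | C=C(C(C)C)Cc1c(OC(C)=O)cc2c(c1O)C(=O)C[C@@H](c1ccccc1)O2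
F6 | step 5 | (2S)-5,7-diacetoxy-6-(3-methyl-2-methylenebutyl)-2-phenylchroman-4-one | C=C(C(C)C)Cc1c(OC(C)=O)cc2c(c1OC(C)=O)C(=O)C[C@@H](c1ccccc1)O2
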